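The route rests on cutting ring A (the pyrrolidin-3-one: N, NCH2, CH(CH3), C=O and the bridgehead α-amino carbon shared with rings B and C) back to an N-allyl amine and a bridgehead methyl ester. The α-methyl ketone is read as an opened cyclopropanol: one titanium-mediated intramolecular Kulinkovich reaction joins the ester carbon to both alkene carbons, closing ring A as a 3-azabicyclo[3.1.0]hexan-1-ol whose strain then releases the CH3 group. The precursor is the pentacyclic amino ester lactone, built by an imide-tethered enone–alkene photocycloaddition, radical cyclobutane fragmentation (seven-membered ring, vicinal quaternary carbons, cyclopentene) and an aldol–translactonisation cascade.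

Key step: step 21

Remark: rings are lettered A (pyrrolidinone), B (piperidine), C (cyclopentane), D (cycloheptane), E (cyclopentene), F (δ-lactone).
Assumption: the α-amino ester carbon is carried in both configurations from 16 to 26 (drawn without descriptor); it is planarised in step 18 and then fixed by the ring system, so both epimers converge. The carbinol carbon of 20 and 21, the hemiaminal carbon of 23 and the cyclopropanol pair of 32 are likewise transient and left undefined.
Assumption: methyl 4-chlorobut-2-ynoate and bis(trimethylsilyl) peroxide are taken as purchasable reagents.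

Step 1
Reactants: 1 2-(trimethylsilyloxy)buta-1,3-diene; 2 methyl 4-chlorobut-2-ynoate
Product: 3 methyl 2-(chloromethyl)-4-(trimethylsilyloxy)cyclohexa-1,4-diene-1-carboxylate
Conditions: toluene, BHT (cat.), 110 °C, sealed tube
Reagents that add atoms: none
Why: Diels–Alder reaction in which the nucleophilic diene terminus (CH2 next to C–OSi) bonds to the β-carbon of the ynoate, so the silyl enol ether carbon ends para to the ester-bearing carbon and the tetrasubstituted alkene carries its two one-carbon arms cis; no stereocentre is formed.

Step 2
Reactants: 3 methyl 2-(chloromethyl)-4-(trimethylsilyloxy)cyclohexa-1,4-diene-1-carboxylate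
Product: 4 [2-(chloromethyl)-4-(trimethylsilyloxy)cyclohexa-1,4-dien-1-yl]methanol
Conditions: i-Bu2AlH, CH2Cl2, −78 °C
Reagents that add atoms: none
Why: 1,2-Reduction of the conjugated ester by the aluminium hydride at low temperature should leave the silyl enol ether and the allylic chloride untouched; no stereocentre.

Step 3
Reactants: 4 [2-(chloromethyl)-4-(trimethylsilyloxy)cyclohexa-1,4-dien-1-yl]methanol
Product: 6 4-[(tert-butyldiphenylsilyloxy)methyl]-3-(chloromethyl)cyclohex-3-en-1-one, via bis-silyl ether 5 (not isolated)
Conditions: TBDPSCl, imidazole, CH2Cl2, 0 °C; then 0.5 M HCl, THF, 0 °C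
Reagents that add atoms: tert-butyl(chloro)diphenylsilane CC(C)(C)[Si](Cl)(c1ccccc1)c1ccccc1
Why: Silylation of the primary alcohol followed by mild acid hydrolysis of the far more labile trimethylsilyl enol ether should give the β,γ-unsaturated ketone without moving the tetrasubstituted double bond; no stereocentre.

Step 4
Reactants: 6 4-[(tert-butyldiphenylsilyloxy)methyl]-3-(chloromethyl)cyclohex-3-en-1-one
Product: 7 5-[(tert-butyldiphenylsilyloxy)methyl]-6-(chloromethyl)-4,7-dihydrooxepin-2(3H)-one
Conditions: Me3SiOOSiMe3, Me3SiOTf (cat.), CH2Cl2, −78 to −30 °C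
Reagents that add atoms: bis(trimethylsilyl) peroxide C[Si](C)(C)OO[Si](C)(C)C
Why: Baeyer–Villiger oxidation under conditions that do not epoxidise alkenes; the allylic CH2 should migrate in preference to the plain primary CH2, so oxygen enters next to the alkene and the ring carbons become a CH2O group and a three-carbon acyl chain held cis in a seven-membered lactone.

Step 5
Reactants: 7 5-[(tert-butyldiphenylsilyloxy)methyl]-6-(chloromethyl)-4,7-dihydrooxepin-2(3H)-one; 8 methyl isocyanoacetate
Product: 9 methyl 2-isocyano-3-{5-[(tert-butyldiphenylsilyloxy)methyl]-2-oxo-2,3,4,7-tetrahydrooxepin-6-yl}propanoate (racemic)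
Conditions: K2CO3, Bu4NI (cat.), MeCN, 0 °C to rt, excess 8
Reagents that add atoms: none
Why: C-alkylation of the acidic isocyanoacetate by SN2 displacement of the primary allylic chloride (iodide catalysis), with excess nucleophile against double alkylation; the new α-centre forms as a racemate, which is acceptable because it is erased in step 18.

Step 6
Reactants: 10 cyclopent-2-en-1-one; 11 but-3-en-1-ylmagnesium bromide
Product: 12 (S)-3-(but-3-en-1-yl)cyclopentan-1-one
Conditions: CuBr·SMe2 (cat.), 1-[2-(diphenylphosphino)ferrocenyl]ethyldicyclohexylphosphine (cat., enantiomer giving the S ketone), t-BuOMe, −75 °C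
Reagents that add atoms: none
Why: Copper-catalysed enantioselective conjugate addition of a Grignard reagent to a cyclic enone; the chiral ferrocenyl diphosphine–copper complex differentiates the enone faces and sets the ring stereocentre, the only source of absolute configuration in the route.

Step 7
Reactants: 12 (S)-3-(but-3-en-1-yl)cyclopentan-1-one
Product: 13 (R)-3-(3-oxocyclopentyl)propanoic acid
Conditions: RuCl3 (cat.), NaIO4, MeCN/CCl4/H2O, rt
Reagents that add atoms: sodium periodate [Na+].[O-]I(=O)(=O)=O; water O
Why: Ruthenium tetroxide cleavage of the terminal alkene to the carboxylic acid with loss of one carbon should not touch the ketone or the stereocentre (the descriptor changes only through CIP priorities).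

Step 8
Reactants: 13 (R)-3-(3-oxocyclopentyl)propanoic acid; 9 methyl 2-isocyano-3-{5-[(tert-butyldiphenylsilyloxy)methyl]-2-oxo-2,3,4,7-tetrahydrooxepin-6-yl}propanoate
Product: 16 α-keto amide (N-[2-oxo-4-((R)-3-oxocyclopentyl)butanoyl] derivative of the amino ester of 9), via acid chloride 14 (not isolated), via imidoyl chloride 15 (not isolated)
Conditions: (COCl)2, DMF (cat.), CH2Cl2, 0 °C to rt; concentrate; 9, CH2Cl2, rt; then H2O, THF
Reagents that add atoms: water O
Why: Nef isocyanide reaction, in which the isocyanide carbon inserts into the C–Cl bond of the acid chloride to give an α-keto imidoyl chloride that hydrolyses to the α-keto amide, so the isocyanide carbon becomes the future NCH2 carbon of ring B; no stereocentre is touched.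

Step 9
Reactants: 16 α-keto amide
Product: 17 (3aS)-1-oxo-1,2,3,3a,4,5-hexahydropentalene-6-carboxamide N-substituted by the amino ester unit (enedione amide)
Conditions: pyrrolidine (cat.), AcOH (cat.), toluene, 4 Å molecular sieves, 40 °C
Reagents that add atoms: none
Why: Intramolecular aldol condensation in which the ketone α-carbon next to the substituted ring carbon attacks the highly electrophilic keto group of the α-keto amide (five-membered ring), and irreversible dehydration to the doubly conjugated tetrasubstituted alkene drains the reversible bridged aldol alternatives; the existing stereocentre is not enolised under these mild conditions.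

Step 10
Reactants: 17 enedione amide
Product: 18 N-Boc imide of 17
Conditions: Boc2O, DMAP (cat.), MeCN, rt
Reagents that add atoms: di-tert-butyl dicarbonate CC(C)(C)OC(=O)OC(=O)OC(C)(C)C
Why: DMAP-catalysed N-acylation of the secondary amide gives the imide, which lowers the amide rotational barrier for the following cyclisation and activates this carbonyl for later reduction; no stereocentre is formed.

Step 11
Reactants: 18 N-Boc imide
Product: 19 head-to-head cyclobutane photoadduct (cyclobutane fused to the cis-bicyclo[3.3.0]octanone, to the N-Boc δ-lactam of ring B and to the seven-membered lactone)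
Conditions: hν (350 nm), CH2Cl2 (dilute, degassed), −20 °C
Reagents that add atoms: none
Why: Intramolecular enone–alkene (2+2) photocycloaddition through the four-atom imide tether, which enforces the head-to-head adduct and a cis-fused lactam (ring B); the bicyclic enone can only react on the face of its ring-fusion hydrogen (cis-bicyclo[3.3.0]octane) and the tether fixes the alkene face, so the two quaternary carbons kept in the target are set relative to the existing stereocentre.

Step 12
Reactants: 19 cyclobutane photoadduct
Product: 20 cyclobutane alcohol (cyclopentanol from the ketone of 19)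
Conditions: NaBH4, CeCl3·7H2O, MeOH/THF, −78 °C
Reagents that add atoms: none
Why: Luche reduction of the cyclopentanone at −78 °C, where imide, lactone and ester should not be attacked; the configuration of the new carbinol is irrelevant because this carbon becomes sp2 in step 14.

Step 13
Reactants: 20 cyclobutane alcohol
Product: 21 O-phenyl thionocarbonate of 20
Conditions: PhOC(S)Cl, pyridine, DMAP (cat.), CH2Cl2, rt
Reagents that add atoms: O-phenyl chlorothionoformate S=C(Cl)Oc1ccccc1
Why: Acylation of the secondary alcohol installs the thiocarbonyl group needed for Barton–McCombie-type radical generation; no stereocentre changes.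

Step 14
Reactants: 21 O-phenyl thionocarbonate
Product: 22 ring-expanded N-Boc lactam (rings B, D and E with the seven-membered lactone)
Conditions: Bu3SnH (slow addition), AIBN (cat.), toluene, 90 °C
Reagents that add atoms: none
Why: Barton–McCombie radical generation followed by cyclobutylcarbinyl radical ring opening, in which β-scission toward the imide-stabilised tertiary radical places the cyclopentene double bond at the former carbinol carbon and merges the four- and five-membered rings into ring D; hydrogen transfer to the planar radical should occur anti to the neighbouring quaternary carbon that carries the cyclopentenyl unit (cis B/D fusion), and this centre stays epimerisable next to the imide carbonyl.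

Step 15
Reactants: 22 ring-expanded N-Boc lactam
Product: 24 N-Boc piperidine (ring B carbonyl removed), via hemiaminal 23 (not isolated)
Conditions: LiBHEt3, THF, −78 °C; then Et3SiH, BF3·OEt2, CH2Cl2, −78 °C
Reagents that add atoms: none
Why: Chemoselective hydride addition to the activated N-Boc lactam carbonyl (more electrophilic than ester and lactone at −78 °C) followed by N-acyliminium ion reduction removes the ring B carbonyl; the adjacent CH centre should be retained because the iminium ion is reduced faster than it tautomerises at this temperature.

Step 16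
Reactants: 24 N-Boc piperidine
Product: 25 primary alcohol (silyl ether of 24 cleaved)
Conditions: HF·pyridine, pyridine/THF, 0 °C to rt
Reagents that add atoms: none
Why: Fluoride-mediated silyl ether cleavage under non-basic conditions, chosen so that the freed primary alcohol does not translactonise before the oxidation; no stereocentre.

Step 17
Reactants: 25 primary alcohol
Product: 26 neopentyl aldehyde
Conditions: Dess–Martin periodinane, NaHCO3, CH2Cl2, 0 °C
Reagents that add atoms: none
Why: Dess–Martin oxidation of the hindered primary alcohol to the non-enolisable aldehyde under buffered conditions should leave carbamate, lactone and alkene intact.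

Step 18
Reactants: 26 neopentyl aldehyde
Product: 28 pentacyclic N-Boc amino ester (rings B to F with free CH2OH), via aldol adduct 27 (not isolated)
Conditions: KOt-Bu, THF, −78 to −30 °C; AcOH quench
Reagents that add atoms: none
Why: Intramolecular aldol addition of the pipecolate ester enolate to the aldehyde closes ring C (5-exo) as the 2-azabicyclo[3.2.1]octane with the bridgehead configuration dictated by the bicycle; the aldol is reversible and only the alkoxide cis to the acyl chain can attack the seven-membered lactone, so irreversible translactonisation to the six-membered lactone (ring F) selects the required carbinol configuration and frees the CH2OH group.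

Step 19
Reactants: 28 pentacyclic N-Boc amino ester
Product: 29 pentacyclic secondary amine
Conditions: CF3CO2H, CH2Cl2, 0 °C
Reagents that add atoms: none
Why: Acidolysis of the tert-butyl carbamate (loss of 2-methylpropene and CO2) gives the secondary amine, and brief exposure at 0 °C should spare the trisubstituted alkene and the lactone.

Step 20
Reactants: 29 pentacyclic secondary amine; 30 3-bromoprop-1-ene (allyl bromide)
Product: 31 N-allyl amino ester
Conditions: K2CO3, MeCN, 50 °C
Reagents that add atoms: none
Why: SN2 N-alkylation of the hindered secondary amine by the reactive allylic bromide; the primary alcohol is not alkylated under carbonate conditions.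

Step 21
Reactants: 31 N-allyl amino ester
Product: 32 cyclopropanol (3-azabicyclo[3.1.0]hexan-1-ol fused to rings B and C)
Conditions: Ti(OiPr)4, c-C5H9MgCl (slow addition), THF, rt
Reagents that add atoms: none
Why: Ligand exchange of the cyclopentene–titanium complex (from c-C5H9MgCl and Ti(OiPr)4) with the N-allyl group gives a titanacyclopropane whose internal carbon adds to the neighbouring bridgehead ester carbonyl, methoxide is lost, and the remaining C–Ti bond closes onto the resulting ketone to give the cyclopropanol. The closest known reaction type is the intramolecular Kulinkovich hydroxycyclopropanation of ω-alkenyl esters, including N-allyl α-amino esters. Ring A closes in a 5-exo-trig sense (alkene carbon onto the exocyclic C=O) and the temporary cyclopropane by 3-exo-trig attack of the terminal CH2–Ti on the same carbonyl carbon. The two new stereocentres are necessarily cis (ring fusion); their orientation relative to the bridgehead substituents is not controlled and need not be, because step 22 cleaves the C(OH)–CH2 bond and equilibrates the methyl-bearing carbon. The step needs chemoselectivity for the hindered bridgehead ester over the δ-lactone of ring F, which is secured by intramolecular delivery from the N-allyl group (the ester carbon is three atoms away, the lactone is remote) and by the cyclopentyl Grignard reagent, whose titanium complex exchanges with terminal alkenes faster than it adds to carbonyl groups; one further equivalent of Grignard reagent is consumed by the free CH2OH.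

Step 22
Reactants: 32 cyclopropanol
Product: 33 target compound CNP0180795.1
Conditions: KOt-Bu (cat.), t-BuOH/THF, 0 °C to rt
Reagents that add atoms: none
Why: Base-induced cyclopropanol ring opening (homoenolate at the less substituted CH2, then protonation) gives the α-methyl ketone, and the same base should equilibrate the enolisable α-carbon to the expected thermodynamic epimer with the methyl group on the face of ring A syn to the one-carbon CH2 bridge and away from the lactone-bearing carbon.

Compound list
1 | 2-(trimethylsilyloxy)buta-1,3-diene | C=CC(=C)O[Si](C)(C)C | starting material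
2 | methyl 4-chlorobut-2-ynoate | COC(=O)C#CCCl | starting material
3 | methyl 2-(chloromethyl)-4-(trimethylsilyloxy)cyclohexa-1,4-diene-1-carboxylate | COC(=O)C1=C(CCl)CC(O[Si](C)(C)C)=CC1 | intermediate
4 | [2-(chloromethyl)-4-(trimethylsilyloxy)cyclohexa-1,4-dien-1-yl]methanol | OCC1=C(CCl)CC(O[Si](C)(C)C)=CC1 | intermediate
5 | bis-silyl ether (tert-butyldiphenylsilyl ether of 4) | C[Si](C)(C)OC1=CCC(CO[Si](c2ccccc2)(c2ccccc2)C(C)(C)C)=C(CCl)C1 | intermediate
6 | 4-[(tert-butyldiphenylsilyloxy)methyl]-3-(chloromethyl)cyclohex-3-en-1-one | O=C1CCC(CO[Si](c2ccccc2)(c2ccccc2)C(C)(C)C)=C(CCl)C1 | intermediate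
7 | 5-[(tert-butyldiphenylsilyloxy)methyl]-6-(chloromethyl)-4,7-dihydrooxepin-2(3H)-one | O=C1CCC(CO[Si](c2ccccc2)(c2ccccc2)C(C)(C)C)=C(CCl)CO1 | intermediate
8 | methyl isocyanoacetate | [C-]#[N+]CC(=O)OC | starting material
9 | methyl 2-isocyano-3-{5-[(tert-butyldiphenylsilyloxy)methyl]-2-oxo-2,3,4,7-tetrahydrooxepin-6-yl}propanoate (racemic) | [C-]#[N+]C(CC1=C(CO[Si](c2ccccc2)(c2ccccc2)C(C)(C)C)CCC(=O)OC1)C(=O)OC | intermediate
10 | cyclopent-2-en-1-one | O=C1C=CCC1 | starting material
11 | but-3-en-1-ylmagnesium bromide | C=CCC[Mg]Br | starting material
12 | (S)-3-(but-3-en-1-yl)cyclopentan-1-one | C=CCC[C@@H]1CC(=O)CC1 | intermediate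
13 | (R)-3-(3-oxocyclopentyl)propanoic acid | OC(=O)CC[C@@H]1CC(=O)CC1 | intermediate
14 | (R)-3-(3-oxocyclopentyl)propanoyl chloride | ClC(=O)CC[C@@H]1CC(=O)CC1 | intermediate
15 | α-keto imidoyl chloride (Nef adduct of 14 and 9; both α-amino carbon epimers) | O=C1CC[C@H](CCC(=O)C(Cl)=NC(CC2=C(CO[Si](c3ccccc3)(c3ccccc3)C(C)(C)C)CCC(=O)OC2)C(=O)OC)C1 | intermediate
16 | α-keto amide: methyl 2-{[2-oxo-4-((R)-3-oxocyclopentyl)butanoyl]amino}-3-{5-[(tert-butyldiphenylsilyloxy)methyl]-2-oxo-2,3,4,7-tetrahydrooxepin-6-yl}propanoate (both α-amino carbon epimers) | O=C1CC[C@H](CCC(=O)C(=O)NC(CC2=C(CO[Si](c3ccccc3)(c3ccccc3)C(C)(C)C)CCC(=O)OC2)C(=O)OC)C1 | intermediate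
17 | enedione amide: (3aS)-1-oxo-1,2,3,3a,4,5-hexahydropentalene-6-carboxamide bearing on nitrogen the amino ester unit of 9 | O=C1CC[C@@H]2CCC(C(=O)NC(CC3=C(CO[Si](c4ccccc4)(c4ccccc4)C(C)(C)C)CCC(=O)OC3)C(=O)OC)=C12 | intermediate
18 | N-Boc imide of 17 | O=C1CC[C@@H]2CCC(C(=O)N(C(=O)OC(C)(C)C)C(CC3=C(CO[Si](c4ccccc4)(c4ccccc4)C(C)(C)C)CCC(=O)OC3)C(=O)OC)=C12 | intermediate
19 | head-to-head cyclobutane photoadduct (cyclobutane fused to the cis-bicyclo[3.3.0]octanone, the N-Boc δ-lactam and the seven-membered lactone) | COC(=O)C1N(C(=O)OC(C)(C)C)C(=O)[C@@]23CC[C@H]4CCC(=O)[C@@]24[C@]5(CO[Si](c6ccccc6)(c6ccccc6)C(C)(C)C)CCC(=O)OC[C@]35C1 | intermediate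
20 | cyclobutane alcohol (cyclopentanol from 19; carbinol configuration undefined) | COC(=O)C1N(C(=O)OC(C)(C)C)C(=O)[C@@]23CC[C@H]4CCC(O)[C@@]24[C@]5(CO[Si](c6ccccc6)(c6ccccc6)C(C)(C)C)CCC(=O)OC[C@]35C1 | intermediate
21 | O-phenyl thionocarbonate of 20 | COC(=O)C1N(C(=O)OC(C)(C)C)C(=O)[C@@]23CC[C@H]4CCC(OC(=S)Oc7ccccc7)[C@@]24[C@]5(CO[Si](c6ccccc6)(c6ccccc6)C(C)(C)C)CCC(=O)OC[C@]35C1 | intermediate
22 | ring-expanded N-Boc lactam (cis-fused rings B and D, cyclopentene ring E, seven-membered lactone, CH2OTBDPS on the quaternary carbon next to the alkene) | CC(C)(C)OC(=O)N1C(=O)[C@H]2CC[C@H]3CCC=C3[C@]3(CO[Si](c4ccccc4)(c4ccccc4)C(C)(C)C)CCC(=O)OC[C@]23CC1C(=O)OC | intermediate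
23 | N-Boc hemiaminal from 22 (hemiaminal carbon undefined) | CC(C)(C)OC(=O)N1C(O)[C@H]2CC[C@H]3CCC=C3[C@]3(CO[Si](c4ccccc4)(c4ccccc4)C(C)(C)C)CCC(=O)OC[C@]23CC1C(=O)OC | intermediate
24 | N-Boc piperidine (methyl pipecolate unit fused to ring D) | CC(C)(C)OC(=O)N1C[C@H]2CC[C@H]3CCC=C3[C@]3(CO[Si](c4ccccc4)(c4ccccc4)C(C)(C)C)CCC(=O)OC[C@]23CC1C(=O)OC | intermediate
25 | primary alcohol from 24 | CC(C)(C)OC(=O)N1C[C@H]2CC[C@H]3CCC=C3[C@]3(CO)CCC(=O)OC[C@]23CC1C(=O)OC | intermediate
26 | neopentyl aldehyde from 25 | CC(C)(C)OC(=O)N1C[C@H]2CC[C@H]3CCC=C3[C@]3(C=O)CCC(=O)OC[C@]23CC1C(=O)OC | intermediate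
27 | aldol adduct (ring C closed, seven-membered lactone still intact, secondary OH cis to the acyl chain) | CC(C)(C)OC(=O)N2C[C@H]3CC[C@H]4CCC=C4[C@@]45CCC(=O)OC[C@]35C[C@@]2(C(=O)OC)[C@H]4O | intermediate
28 | pentacyclic N-Boc amino ester (rings B to F; bridgehead CO2Me; free CH2OH) | CC(C)(C)OC(=O)N2C[C@H]3CC[C@H]4CCC=C4[C@@]45CCC(=O)O[C@@H]4[C@@]2(C[C@@]35CO)C(=O)OC | intermediate
29 | pentacyclic secondary amine | N2C[C@H]3CC[C@H]4CCC=C4[C@@]45CCC(=O)O[C@@H]4[C@@]2(C[C@@]35CO)C(=O)OC | intermediate
30 | 3-bromoprop-1-ene (allyl bromide) | C=CCBr | starting material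
31 | N-allyl amino ester | C=CCN2C[C@H]3CC[C@H]4CCC=C4[C@@]45CCC(=O)O[C@@H]4[C@@]2(C[C@@]35CO)C(=O)OC | intermediate
32 | cyclopropanol (cis-fused 3-azabicyclo[3.1.0]hexan-1-ol on the bridgehead carbon; both cis-fused diastereomers) | C1C2CN3C[C@H]4CC[C@H]5CCC=C5[C@@]56CCC(=O)O[C@@H]5[C@@]3(C[C@@]46CO)C12O | intermediate
33 | CNP0180795.1 | C[C@@H]1CN2C[C@H]3CC[C@H]4CCC=C4[C@@]45CCC(=O)O[C@@H]4[C@@]2(C[C@@]35CO)C1=O | target

Total step count: 22. Longest linear sequence: 20 steps (steps 1 to 5, then 8 to 22).

Steps most likely to fail

Step 11. Closure to a cyclobutane with four fully substituted carbons may not compete with unproductive decay of the excited enedione, or imide conformers that cannot fold may dominate. The fallback is a ground-state polar cycloaddition instead of a photochemical one. It sets out from 18: EtAlCl2 in CH2Cl2 at −78 °C activates the enedione, the tetrasubstituted alkene attacks the amide-bearing β-carbon (closing the six-membered lactam), and the tertiary carbocation collapses onto the aluminium enolate at the α-carbon. This Michael–aldol-type sequence has the same tether-enforced topology and comes back to the route at 19 without any new compound (F0).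

Step 14. The secondary radical may take hydrogen from the stannane before the ring opens, or the other cyclobutane bond may break. The fallback is an electron-transfer fragmentation at the ketone stage. It sets out from 19: SmI2 (THF, HMPA, t-BuOH, −78 °C) forms the ketyl, which is relieved only by scission toward the imide-bearing carbon; that radical is reduced to the samarium imide enolate, and protonation gives the ring-expanded keto imide F1. Equilibrating enol triflate formation toward the more substituted position (Tf2O, 2,6-di-tert-butyl-4-methylpyridine, CH2Cl2) gives the enol triflate F2. Reduction with Pd(OAc)2, PPh3, HCO2H and Bu3N in DMF comes back to the route at 22.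

Step 21. The Grignard reagent or the titanium alkene complex may attack the δ-lactone of ring F instead of being delivered to the hindered bridgehead ester. The fallback is a Dieckmann route that still closes ring A last. It sets out from 29: aza-Michael addition to methyl acrylate (MeOH, 50 °C) gives the β-amino ester F3. Dieckmann condensation onto the bridgehead ester (KOt-Bu, THF, 0 °C), driven by the enolisable product, gives the ring A β-keto ester F4. C-methylation (MeI, K2CO3, acetone) gives the methylated β-keto ester F5. Krapcho dealkoxycarbonylation (LiCl, wet DMSO, 130 °C), with equilibration of the methyl-bearing carbon, comes back to the route at 33.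

Further compounds
F0 | step 11 | none | none
F1 | step 14 | ring-expanded keto imide (cyclopentanone in place of the cyclopentene of 22) | CC(C)(C)OC(=O)N1C(=O)[C@H]2CC[C@H]3CCC(=O)C3[C@]3(CO[Si](c4ccccc4)(c4ccccc4)C(C)(C)C)CCC(=O)OC[C@]23CC1C(=O)OC
F2 | step 14 | enol triflate of F1 (double bond toward the ring-fusion carbon) | CC(C)(C)OC(=O)N1C(=O)[C@H]2CC[C@H]3CCC(OS(=O)(=O)C(F)(F)F)=C3[C@]3(CO[Si](c4ccccc4)(c4ccccc4)C(C)(C)C)CCC(=O)OC[C@]23CC1C(=O)OC
F3 | step 21 | β-amino ester (N-(2-methoxycarbonylethyl) derivative of 29) | COC(=O)CCN2C[C@H]3CC[C@H]4CCC=C4[C@@]45CCC(=O)O[C@@H]4[C@@]2(C[C@@]35CO)C(=O)OC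
F4 | step 21 | ring A β-keto ester (4-methoxycarbonylpyrrolidin-3-one) | COC(=O)C1CN2C[C@H]3CC[C@H]4CCC=C4[C@@]45CCC(=O)O[C@@H]4[C@@]2(C[C@@]35CO)C1=O
F5 | step 21 | methylated β-keto ester (4-methyl-4-methoxycarbonylpyrrolidin-3-one) | COC(=O)C1(C)CN2C[C@H]3CC[C@H]4CCC=C4[C@@]45CCC(=O)O[C@@H]4[C@@]2(C[C@@]35CO)C1=O
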